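Start with the easy count. If each D takes one X, the flask charged with 1.80 equiv of X has a spare of 0.800 per D charged, the spare being the X charged per D less the one X each D takes; a negative spare is D that the X cannot reach.

| flask | D | X | Q | remark | time |
|---|---|---|---|---|---|
| south-west | 0.25 M | 1.8 equiv | 0.25 M | run made earlier |  |
| east | 1 M | 1.8 equiv | 0.25 M | run made earlier |  |
| south | 0.50 M | 3.6 equiv | 0.25 M | run made earlier |  |
| flask | 0.50 M | 1.80 equiv | 0.250 M |  | 20 h |

| run | time / h | E / % | D / % |
|---|---|---|---|
| south-west | 1.33 | 67.6 | 27.8 |
| south-west | 3.00 | 81.0 | 14.5 |
| south-west | 6.00 | 83.8 | 4.4 |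
| south-west | 12.0 | 81.6 | 1.3 |
| south-west | 25.0 | 67.0 | 0 |
| east | 1.33 | 72.1 | 24.9 |
| east | 3.00 | 81.6 | 13.5 |
| east | 6.00 | 83.9 | 4.6 |
| east | 12.0 | 79.0 | 1.0 |
| east | 25.0 | 66.4 | 0 |
| south | 1.33 | 87.0 | 11.9 |
| south | 3.00 | 93.8 | 0.5 |
| south | 6.00 | 90.3 | 0 |
| south | 12.0 | 80.4 | 0.3 |
| south | 25.0 | 63.2 | 0 |

(readings scatter by 1 percentage point)



* the moment within 20 h at which there is most E
* the amount of E, in percent of the D charged, at that time
* earliest time at which at least nineteen twentieths of that best amount are there
* latest time at which they still are

Two chemists dispute this flask. The first holds to the count: the south run has the same D as the flask, its spare of 2.60 is positive just as the flask's is, and so, since every D is covered in both, the flask should copy that run, with E near 93.8% at 3.00 h. The second works with the fraction left and not the fraction made: at that time the south-west and east runs, which have the flask's spare, still hold 14.5% and 13.5% of their D against 0.5% in the south run, so the room for E in the south-west run is 85.5%, which is less than the first chemist's figure. Those two runs, at 0.25 M and 1 M of D, nearly coincide, so she takes their curve for the flask at 0.50 M. Hers is the forecast, which puts most E at 6 h with 84.5% and the window from 2.7 h to 12 h, on the ground that “the ratio X/D governs conversion”.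

The simulation sides with the forecast: in the flask most E stands at 5.66 h with 86.0%, and the window runs from 2.76 h to 11.0 h.

    D ⇌ J + L, settled at all times (K = 0.00990 M)
    X + J → E (k = 38.3 /M/h)
    E ⇌ Z (K = 2.80, k = 0.0201 /h)
    X + Q → G (k = 0.0755 /M/h)

The largest single effect on the best in this flask is the loss of E to Z, both ways: the run without that step gives 99.8% against 86.0%, a gap of 14 percentage points, whereas the consumption of X, which is a part of the reason, accounts for 5 points. By 20.0 h the spare of 0.800, less the 0.214 per D that went with Q to G, comes to 0.586, and the flask holds 0.588 of X per D charged, with 0.16% of its D still unreacted. The count has its region where the spare is negative: a neighbour flask charged with 0.450 equiv of X is short by 0.550 per D charged and ends with 53.6% of its D left.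

Readings and results are calculated with constants of no real substance; noise was put on by code.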